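**Retrosynthetic overview**
1. Target ⇒ O‑acylation of the primary C19' alcohol ⇒ Wittig cuts at C11=C12 and C11'=C12'. These give a C15 keto‑enal (ring B end), a C10 bis(phosphonium) salt and a C15 lactol (ring A end).
2. Two molecules of the keto‑enal ⇒ oxidative scission of the central C=C of one C2‑symmetric C30 trienedione ⇒ N–O cleavage of a bis(spiro‑isoxazoline), the isoxazoline serving as a masked aldol.
3. Key step: twofold nitrile oxide [3+2] cycloaddition. The bis(nitrile oxide) of 2,7‑dimethylocta‑2,4,6‑trienedial reacts with two (5R)‑4‑methylidene‑3,3,5‑trimethylcyclohexanones. Both C7–C8 bonds, both C6–O stereocentres and two rings arise together.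
4. Lactol ⇒ i‑Bu2AlH reduction of a 4‑alkynylbutenolide ⇒ Sonogashira coupling of the ring A enyne with 4‑bromofuran‑2(5H)‑one. The butenolide ring locks the C9'=C10' geometry and tells C19' from C11'.
5. Ring order: carbocycles A and B are carried in from ketoisophorone through (4R,6R)‑actinol, and the butenolide is bought. The two isoxazolines form simultaneously in step 6 and are opened in step 7. The lactol ring opens in step 15.

Assumption: the SMILES is read as (3'R,5R,6R) with an all‑trans chain (9'Z only by CIP rank of CH2O); compounds 6, 16 and the ene‑reductase are taken as catalogue items.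

**Step 1**
Reactants: 1 ketoisophorone (2,6,6‑trimethylcyclohex‑2‑ene‑1,4‑dione)
Product: 2 (6R)‑2,2,6‑trimethylcyclohexane‑1,4‑dione ((6R)‑levodione)
Conditions: ene‑reductase OYE2, NADP+ (cat.), glucose dehydrogenase, D‑glucose, potassium phosphate buffer pH 7, 30 °C, extract at full conversion
Reagents that add atoms: none
Why: Biocatalytic asymmetric conjugate (ene) reduction in which the flavin delivers hydride and a tyrosine the proton in a trans fashion across the C2=C3 bond, the benchmark reaction of Old Yellow Enzymes, which sets the methyl‑bearing centre as (6R).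

**Step 2**
Reactants: 2 (6R)‑levodione
Product: 3 (4R,6R)‑4‑hydroxy‑2,2,6‑trimethylcyclohexan‑1‑one ((4R,6R)‑actinol)
Conditions: Li[HB(s‑Bu)3] (1.05 equiv), THF, −78 °C; then H2O
Reagents that add atoms: none
Why: Chemo‑ and diastereoselective hydride reduction in which the bulky borohydride ignores the carbonyl flanked by CMe2 and CHMe and attacks the open C4 carbonyl from the equatorial side because the axial trajectory is blocked by the syn‑axial C2 methyl, giving the axial (4R) alcohol trans to the C6 methyl.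

**Step 3**
Reactants: 3 (4R,6R)‑actinol
Product: 4 (1R,5R)‑3,3,5‑trimethyl‑4‑methylidenecyclohexan‑1‑ol
Conditions: Cp2TiMe2 (3 equiv), toluene, 70 °C, dark
Reagents that add atoms: dimethyltitanocene Cp2TiMe2, [CH3-].[CH3-].[Ti+4].c1cc[cH-]c1.c1cc[cH-]c1
Why: Petasis methylenation through Cp2Ti=CH2 ([2+2] then cycloreversion) is non‑basic, so the hindered enolisable ketone is olefinated without epimerising the adjacent methyl‑bearing centre, the free hydroxyl merely consuming one extra equivalent of reagent.

**Step 4**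
Reactants: 4 (1R,5R)‑3,3,5‑trimethyl‑4‑methylidenecyclohexan‑1‑ol
Product: 5 (5R)‑3,3,5‑trimethyl‑4‑methylidenecyclohexan‑1‑one
Conditions: Pr4N[RuO4] (5 mol %), N‑methylmorpholine N‑oxide, 4 Å molecular sieves, CH2Cl2, rt
Reagents that add atoms: none
Why: Ley–Griffith oxidation of the secondary alcohol under neutral conditions leaves the exocyclic alkene in place and removes the axial hydroxyl so that the ring now sits firmly in the chair having the C5 methyl equatorial.

**Step 5**
Reactants: 6 (2E,4E,6E)‑2,7‑dimethylocta‑2,4,6‑trienedial (C10 dialdehyde)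
Product: 7 (2E,4E,6E)‑2,7‑dimethylocta‑2,4,6‑trienedial (1E,8E)‑dioxime
Conditions: NH2OH·HCl, NaOAc, EtOH–H2O, rt
Reagents that add atoms: hydroxylamine hydrochloride, [NH3+]O.[Cl-]
Why: Simple condensation (oxime formation) at both aldehyde groups, the conjugated E,E‑dioxime being the thermodynamic product.

**Step 6 (key step)**
Reactants: 7 C10 dioxime; 5 (5R)‑3,3,5‑trimethyl‑4‑methylidenecyclohexan‑1‑one (two molecules react)
Product: 9 C2‑symmetric bis(spiro‑isoxazoline) dione (2E,4E,6E)‑2,7‑bis[(5R,10R)‑6,6,10‑trimethyl‑8‑oxo‑1‑oxa‑2‑azaspiro[4.5]dec‑2‑en‑3‑yl]octa‑2,4,6‑triene, via bis(nitrile oxide) 8 (not isolated)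
Conditions: PhI(OAc)2 (2.2 equiv, syringe pump, 10 h), 5 (3 equiv, excess recovered), CH2Cl2–MeOH 9:1, 0 °C to rt; chromatography removes the minor diastereomers
Reagents that add atoms: none
Why: Twofold Huisgen nitrile oxide–alkene 1,3‑dipolar cycloaddition in which each dipole oxygen bonds to the fully substituted alkene carbon of 5 (the usual 5,5‑disubstituted regiochemistry) and each dipole approaches the chair of 5 anti to the axial methyl of the neighbouring CMe2 group, so that the new C–O bond is axial and cis to the equatorial C5 methyl, which sets both (5R) spiro centres and closes two isoxazoline rings in one operation.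

**Step 7**
Reactants: 9 bis(spiro‑isoxazoline) dione
Product: 10 (3E,5E,7E)‑1,10‑bis[(1R,6R)‑1‑hydroxy‑2,2,6‑trimethyl‑4‑oxocyclohexyl]‑3,8‑dimethyldeca‑3,5,7‑triene‑2,9‑dione
Conditions: Mo(CO)6 (2 equiv), MeCN–H2O 15:1, 80 °C
Reagents that add atoms: water, O
Why: Reductive N–O bond cleavage of both isoxazolines by Mo(CO)6 followed by hydrolysis of the resulting β‑hydroxy imines unmasks two aldol units without touching C=C or C=O bonds and without involving the C–O stereocentres.

**Step 8**
Reactants: 10 C30 bis(β‑hydroxy ketone)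
Product: 12 (2E)‑5‑[(1R,6R)‑1‑hydroxy‑2,2,6‑trimethyl‑4‑oxocyclohexyl]‑3‑methyl‑4‑oxopent‑2‑enal (two molecules per molecule of 10), via central syn‑diol 11 (not isolated)
Conditions: OsO4 (2 mol %), NaIO4 (2.1 equiv), 2,6‑lutidine, dioxane–H2O 3:1, 0 °C to rt; use 12 promptly
Reagents that add atoms: osmium tetroxide, O=[Os](=O)(=O)=O; sodium periodate, [Na+].[O-]I(=O)(=O)=O
Why: Lemieux–Johnson cleavage (catalytic dihydroxylation then periodate glycol scission) in which electrophilic OsO4 picks the central disubstituted C=C, the only one not directly deactivated by a ketone, so that one molecule of 10 gives two identical molecules of 12 with the E enone geometry and both ring stereocentres untouched.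

**Step 9**
Reactants: 3 (4R,6R)‑actinol
Product: 13 (1S,4R,6R)‑1‑ethynyl‑2,2,6‑trimethylcyclohexane‑1,4‑diol (major C1 epimer)
Conditions: HC≡CMgBr (4 equiv), THF, 0 to 45 °C; then H2O
Reagents that add atoms: ethynylmagnesium bromide, C#C[Mg]Br
Why: Grignard 1,2‑addition (ethynylation) to the hindered ketone after deprotonation of the hydroxyl, mainly by axial attack, the new carbinol centre and the neighbouring methine both being erased in step 10 so that only the (4R) carbinol matters.

**Step 10**
Reactants: 13 ethynyl diol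
Product: 15 (1R)‑4‑ethynyl‑3,5,5‑trimethylcyclohex‑3‑en‑1‑yl acetate, via 4‑O‑monoacetate 14 (not isolated)
Conditions: Ac2O (1.2 equiv), DMAP (cat.), pyridine, rt; then POCl3 (3 equiv), 95 °C
Reagents that add atoms: acetic anhydride, CC(=O)OC(C)=O
Why: Selective acetylation of the secondary alcohol followed by POCl3–pyridine dehydration of the tertiary propargylic alcohol, which can lose only the single β‑hydrogen at C6 and therefore gives the tetrasubstituted enyne regiospecifically while the (R) acetate centre is untouched.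

**Step 11**
Reactants: 15 enyne acetate; 16 4‑bromofuran‑2(5H)‑one
Product: 17 4‑{[(4R)‑4‑acetoxy‑2,6,6‑trimethylcyclohex‑1‑en‑1‑yl]ethynyl}furan‑2(5H)‑one
Conditions: PdCl2(PPh3)2 (3 mol %), CuI (6 mol %), Et3N, THF, rt
Reagents that add atoms: none
Why: Sonogashira coupling of the terminal enyne at the vinylogous acyl bromide, a highly activated sp2 halide, so that the future C19' and C11' carbons are held cis on the C9'=C10' bond by the ring.

**Step 12**
Reactants: 17 alkynyl butenolide
Product: 18 4‑{[(4R)‑4‑hydroxy‑2,6,6‑trimethylcyclohex‑1‑en‑1‑yl]ethynyl}‑2,5‑dihydrofuran‑2‑ol (lactol, anomer mixture)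
Conditions: i‑Bu2AlH (2.5 equiv), CH2Cl2, −78 °C; aq. potassium sodium tartrate, no acid; use at once
Reagents that add atoms: none
Why: Low‑temperature i‑Bu2AlH reduction stops at the aluminated hemiacetal stage for both esters, so work‑up gives the lactol (a masked Z‑4‑hydroxy‑enal) and at the same time frees the ring A hydroxyl.

**Step 13**
Reactants: 6 C10 dialdehyde
Product: 19 (2E,4E,6E)‑2,7‑dimethylocta‑2,4,6‑triene‑1,8‑diol
Conditions: NaBH4, MeOH–CH2Cl2, 0 °C
Reagents that add atoms: none
Why: Borohydride 1,2‑reduction of both conjugated aldehydes leaves the triene geometry unchanged.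

**Step 14**
Reactants: 19 C10 diol
Product: 20 [(2E,4E,6E)‑2,7‑dimethylocta‑2,4,6‑triene‑1,8‑diyl]bis(triphenylphosphonium) dibromide
Conditions: PPh3·HBr (2.05 equiv), MeOH, rt
Reagents that add atoms: triphenylphosphine hydrobromide, [Br-].c1ccc(cc1)[PH+](c1ccccc1)c1ccccc1
Why: Acid‑promoted ionisation of the polyenylic alcohols and capture of the delocalised cation by PPh3 at the primary terminus (standard allylic phosphonium salt formation) gives the crystalline all‑E bis‑salt.

**Step 15**
Reactants: 20 C10 bis(phosphonium) dibromide; 18 lactol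
Product: 22 {(2E,4E,6E,8E,10Z)‑11‑(hydroxymethyl)‑13‑[(4R)‑4‑hydroxy‑2,6,6‑trimethylcyclohex‑1‑en‑1‑yl]‑2,7‑dimethyltrideca‑2,4,6,8,10‑pentaen‑12‑yn‑1‑yl}triphenylphosphonium bromide, via mono‑ylide 21 (not isolated)
Conditions: 20 (3 equiv), NaOMe (1 equiv), CH2Cl2–MeOH, 0 °C to rt, dark
Reagents that add atoms: none
Why: Wittig olefination of the ring‑opened hydroxy‑enal tautomer of the lactol by the semi‑stabilised mono‑ylide forms the C11'=C12' bond mainly E, releases the C19' hydroxyl and keeps the ring‑derived C9'=C10' geometry, the large excess of cheap 20 suppressing double condensation.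

**Step 16**
Reactants: 22 C25 phosphonium bromide; 12 keto‑enal
Product: 24 19'‑hydroxy carotenoid (the target lacking the hexanoyl group), via polyenyl ylide 23 (not isolated)
Conditions: NaN(SiMe3)2 (1 equiv), THF, −78 °C; then 12, −78 to 0 °C, dark
Reagents that add atoms: none
Why: Wittig olefination in which the polyenyl ylide attacks the aldehyde of 12 far faster than either ketone and is too weak a base to form the tertiary alkoxide needed for retro‑aldol cleavage, creating the C11=C12 bond (E isomer purified by chromatography in dim light).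

**Step 17**
Reactants: 24 19'‑hydroxy carotenoid
Product: 25 target CNP0125554.1
Conditions: hexanoyl chloride (1.05 equiv), 2,4,6‑collidine, CH2Cl2, −78 to −30 °C, dark
Reagents that add atoms: hexanoyl chloride, CCCCCC(=O)Cl
Why: Kinetically controlled O‑acylation (acid chloride plus collidine at low temperature) esterifies the unhindered primary allylic hydroxyl much faster than the secondary ring A hydroxyl or the tertiary ring B hydroxyl and creates no stereocentre.

**Compound list**
1 | ketoisophorone | O=C1C(C)=CC(=O)CC1(C)C | starting material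
2 | (6R)‑levodione | O=C1[C@H](C)CC(=O)CC1(C)C | intermediate
3 | (4R,6R)‑actinol | O=C1[C@H](C)C[C@@H](O)CC1(C)C | intermediate
4 | (1R,5R)‑3,3,5‑trimethyl‑4‑methylidenecyclohexan‑1‑ol | C=C1[C@H](C)C[C@@H](O)CC1(C)C | intermediate
5 | (5R)‑3,3,5‑trimethyl‑4‑methylidenecyclohexan‑1‑one | C=C1[C@H](C)CC(=O)CC1(C)C | intermediate
6 | (2E,4E,6E)‑2,7‑dimethylocta‑2,4,6‑trienedial | O=C/C(C)=C/C=C/C=C(C)/C=O | starting material
7 | C10 (E,E)‑dioxime | O/N=C/C(C)=C/C=C/C=C(C)/C=N/O | intermediate
8 | C10 bis(nitrile oxide) | [O-][N+]#C/C(C)=C/C=C/C=C(C)/C#[N+][O-] | intermediate (not isolated)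
9 | C2‑symmetric bis(spiro‑isoxazoline) dione | C1[C@]2([C@H](C)CC(=O)CC2(C)C)ON=C1/C(C)=C/C=C/C=C(C)/C1=NO[C@]2(C1)[C@H](C)CC(=O)CC2(C)C | intermediate
10 | C30 bis(β‑hydroxy ketone) trienedione | O=C(C[C@@]1(O)[C@H](C)CC(=O)CC1(C)C)/C(C)=C/C=C/C=C(C)/C(=O)C[C@@]1(O)[C@H](C)CC(=O)CC1(C)C | intermediate
11 | central 5,6‑syn‑diol of 10 (both syn diastereomers) | O=C(C[C@@]1(O)[C@H](C)CC(=O)CC1(C)C)/C(C)=C/C(O)C(O)/C=C(C)/C(=O)C[C@@]1(O)[C@H](C)CC(=O)CC1(C)C | intermediate (not isolated)
12 | (2E)‑5‑[(1R,6R)‑1‑hydroxy‑2,2,6‑trimethyl‑4‑oxocyclohexyl]‑3‑methyl‑4‑oxopent‑2‑enal | O=C/C=C(\C)C(=O)C[C@@]1(O)[C@H](C)CC(=O)CC1(C)C | intermediate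
13 | (1S,4R,6R)‑1‑ethynyl‑2,2,6‑trimethylcyclohexane‑1,4‑diol | C#C[C@]1(O)[C@H](C)C[C@@H](O)CC1(C)C | intermediate
14 | 4‑O‑monoacetate of 13 | C#C[C@]1(O)[C@H](C)C[C@@H](OC(C)=O)CC1(C)C | intermediate (not isolated)
15 | (1R)‑4‑ethynyl‑3,5,5‑trimethylcyclohex‑3‑en‑1‑yl acetate | C#CC1=C(C)C[C@@H](OC(C)=O)CC1(C)C | intermediate
16 | 4‑bromofuran‑2(5H)‑one | O=C1C=C(Br)CO1 | starting material
17 | 4‑alkynylbutenolide acetate | O=C1C=C(C#CC2=C(C)C[C@@H](OC(C)=O)CC2(C)C)CO1 | intermediate
18 | lactol (anomer mixture) | OC1C=C(C#CC2=C(C)C[C@@H](O)CC2(C)C)CO1 | intermediate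
19 | (2E,4E,6E)‑2,7‑dimethylocta‑2,4,6‑triene‑1,8‑diol | OC/C(C)=C/C=C/C=C(C)/CO | intermediate
20 | C10 bis(triphenylphosphonium) dibromide | [Br-].[Br-].c1ccccc1[P+](c1ccccc1)(c1ccccc1)C/C(C)=C/C=C/C=C(C)/C[P+](c1ccccc1)(c1ccccc1)c1ccccc1 | intermediate
21 | mono‑ylide of 20 | [Br-].c1ccccc1[P+](c1ccccc1)(c1ccccc1)C/C(C)=C/C=C/C=C(C)/[CH-][P+](c1ccccc1)(c1ccccc1)c1ccccc1 | intermediate (not isolated)
22 | C25 phosphonium bromide | [Br-].OC\C(C#CC1=C(C)C[C@@H](O)CC1(C)C)=C/C=C/C(C)=C/C=C/C=C(C)/C[P+](c1ccccc1)(c1ccccc1)c1ccccc1 | intermediate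
23 | ylide of 22 | OC\C(C#CC1=C(C)C[C@@H](O)CC1(C)C)=C/C=C/C(C)=C/C=C/C=C(C)/[CH-][P+](c1ccccc1)(c1ccccc1)c1ccccc1 | intermediate (not isolated)
24 | 19'‑hydroxy carotenoid | OC\C(C#CC1=C(C)C[C@@H](O)CC1(C)C)=C/C=C/C(C)=C/C=C/C=C(C)/C=C/C=C(\C)C(=O)C[C@@]1(O)[C@H](C)CC(=O)CC1(C)C | intermediate
25 | CNP0125554.1 | CCCCCC(=O)OC\C(C#CC1=C(C)C[C@@H](O)CC1(C)C)=C/C=C/C(C)=C/C=C/C=C(C)/C=C/C=C(\C)C(=O)C[C@@]1(O)[C@H](C)CC(=O)CC1(C)C | target

**Totals**
Total step count: 17.
Longest linear sequence: 9 steps (1, 2, 3, 4, 6, 7, 8, 16, 17). The ring A branch (1, 2, 9, 10, 11, 12, 15, 16, 17) is equally long.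

**The three steps most likely to fail, each with one fallback**

Step 6. The alkene of 5 is flanked by CMe2 and CHMe, so furoxan formation, oligomerisation of 8 or a modest facial ratio could ruin the double cycloaddition. The fallback makes the C6–C7 bond by tethered carbonyl addition instead of cycloaddition. It sets out from 3 and comes back at 12.
- Acylation of 3 with bromoacetyl bromide and pyridine gives (1R,5R)‑3,3,5‑trimethyl‑4‑oxocyclohexyl bromoacetate F1.
- SmI2 in THF at −78 °C turns it into a samarium enolate that hangs from the axial oxygen. It can reach the ketone only from that face (intramolecular Reformatsky reaction). This gives the bridged hydroxy lactone F2, with the side‑chain carbon trans and the hydroxyl cis to the ring methyl.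
- Two equivalents of Ph3P=CHCH3 open the lactone to the acyl ylide F3.
- Wittig reaction with excess aqueous glyoxal gives the E hydroxy keto‑enal F4.
- Pr4N[RuO4]/N‑methylmorpholine N‑oxide oxidation of its secondary alcohol delivers 12.

Step 8. OsO4 may not discriminate cleanly between the central and the two enone double bonds of 10. The fallback avoids any scission by using a C5 dipole whose far end is already an aldehyde equivalent. It sets out from 5 and comes back at 12.
- Purchased (E)‑4,4‑dimethoxy‑2‑methylbut‑2‑enal is condensed with hydroxylamine to the acetal oxime F5.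
- F5 is oxidised with PhI(OAc)2 in the presence of 5 to the mono(spiro‑isoxazoline) acetal F6.
- Mo(CO)6 in wet acetonitrile gives the β‑hydroxy enone acetal F7.
- Dilute aqueous oxalic acid hydrolyses the acetal to 12.

Step 15. The step combines a statistical mono‑olefination of a symmetric bis‑salt with a lactol that aromatises to a furan on traces of acid. The fallback desymmetrises at the alcohol stage. It sets out from 19 (together with 18) and comes back at 22.
- One equivalent of PPh3·HBr converts 19 into the hydroxy phosphonium bromide F8, which is separated from diol and bis‑salt by solubility.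
- Its ylide reacts with 18 to give the pentaenyne triol F9.
- The polyenylic C12 hydroxyl of F9 ionises far more readily than the cross‑conjugated C19' hydroxyl, so one further equivalent of PPh3·HBr gives 22.

**Further compounds**
F1 | step 6 | (1R,5R)‑3,3,5‑trimethyl‑4‑oxocyclohexyl bromoacetate | O=C1[C@H](C)C[C@@H](OC(=O)CBr)CC1(C)C
F2 | step 6 | bridged hydroxy lactone (5‑hydroxy‑6,6,9‑trimethyl‑2‑oxabicyclo[3.2.2]nonan‑3‑one) | O=C1C[C@@]2(O)[C@H](C)C[C@@H](O1)CC2(C)C
F3 | step 6 | acyl ylide | CC(C(=O)C[C@@]1(O)[C@H](C)C[C@@H](O)CC1(C)C)=P(c1ccccc1)(c1ccccc1)c1ccccc1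
F4 | step 6 | E hydroxy keto‑enal | O=C/C=C(\C)C(=O)C[C@@]1(O)[C@H](C)C[C@@H](O)CC1(C)C
F5 | step 8 | (E)‑4,4‑dimethoxy‑2‑methylbut‑2‑enal (E)‑oxime | COC(OC)/C=C(\C)/C=N/O
F6 | step 8 | mono(spiro‑isoxazoline) acetal | COC(OC)/C=C(\C)C1=NO[C@]2(C1)[C@H](C)CC(=O)CC2(C)C
F7 | step 8 | β‑hydroxy enone acetal | COC(OC)/C=C(\C)C(=O)C[C@@]1(O)[C@H](C)CC(=O)CC1(C)C
F8 | step 15 | hydroxy phosphonium bromide | [Br-].OC/C(C)=C/C=C/C=C(C)/C[P+](c1ccccc1)(c1ccccc1)c1ccccc1
F9 | step 15 | pentaenyne triol | OC\C(C#CC1=C(C)C[C@@H](O)CC1(C)C)=C/C=C/C(C)=C/C=C/C=C(C)/CO
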